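The dibenzo-1,4-dioxin is opened at the bond between the oxygen on the central carbon of the pentaoxygenated ring D and C2 of the dibenzofuran ring C. Ring D is 2,6-difluoro-3,5-dimethoxybenzaldehyde: its formyl group activates both fluorides for SNAr with the 1-hydroxydibenzofuran (rings A–C) and the arm phenol (rings E–H), and Dakin oxidation turns the formyl carbon into a phenol. The key step, an intramolecular Ullmann O-arylation, closes the dioxin from this open 2-(2-bromoaryloxy)phenol. It exploits the ortho pair O1/C2–Br on ring C and the adjacent O-bearing carbons of ring D. Global demethylation follows.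

Key step: step 21

Remark on the chemistry: the target has no stereocentre; the tetra-ortho-oxygenated E–F biaryl axis is undefined in the structure and is formed without control.
Remark on the chemistry: 2-fluoro-4,6-dimethoxybenzaldehyde (2) and 2,6-difluoro-3,5-dimethoxybenzaldehyde (29) are assumed to be catalogue compounds.
Remark on notation: A = 3,5-dioxygenated phenoxy ring; B and C = benzo rings of the dibenzofuran (ring C carries O1 and C2, dibenzofuran numbering); D = pentaoxygenated dioxin ring; E–F = biaryl; G and H = the two outer phenoxy rings.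

Step 1
Reactants: 1 2,4,6-trimethoxyphenol; 2 2-fluoro-4,6-dimethoxybenzaldehyde
Product: 3 2,4-dimethoxy-6-(2,4,6-trimethoxyphenoxy)benzaldehyde
Conditions: Cs2CO3, DMSO, 110 °C
Reagents that add atoms: none
Why: SNAr (addition–elimination through a Meisenheimer complex) of the phenoxide on the fluoride ortho to the formyl group, both methoxy groups being meta to fluorine.

Step 2
Reactants: 3 2,4-dimethoxy-6-(2,4,6-trimethoxyphenoxy)benzaldehyde
Product: 5 2,4-dimethoxy-6-(2,4,6-trimethoxyphenoxy)phenol, via aryl formate 4 (not isolated)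
Conditions: mCPBA, CH2Cl2, 0 °C to rt; then K2CO3, MeOH, rt
Reagents that add atoms: mCPBA, O=C(OO)c1cccc(Cl)c1
Why: Dakin-type Baeyer–Villiger oxidation in which the aryl group with two ortho oxygens and a para methoxy migrates, followed by methanolysis of the formate.

Step 3
Reactants: 5 2,4-dimethoxy-6-(2,4,6-trimethoxyphenoxy)phenol; 2 2-fluoro-4,6-dimethoxybenzaldehyde
Product: 6 2-[2,4-dimethoxy-6-(2,4,6-trimethoxyphenoxy)phenoxy]-4,6-dimethoxybenzaldehyde
Conditions: Cs2CO3, DMSO, 130 °C
Reagents that add atoms: none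
Why: second SNAr on an ortho-fluorobenzaldehyde, here with a 2,6-disubstituted but electron-rich phenoxide.

Step 4
Reactants: 6 2-[2,4-dimethoxy-6-(2,4,6-trimethoxyphenoxy)phenoxy]-4,6-dimethoxybenzaldehyde
Product: 8 2-[2,4-dimethoxy-6-(2,4,6-trimethoxyphenoxy)phenoxy]-4,6-dimethoxyphenol, via aryl formate 7 (not isolated)
Conditions: mCPBA, CH2Cl2, 0 °C to rt; then K2CO3, MeOH, rt
Reagents that add atoms: mCPBA, O=C(OO)c1cccc(Cl)c1
Why: Dakin-type Baeyer–Villiger oxidation of an ortho,ortho,para-trioxygenated benzaldehyde and formate methanolysis.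

Step 5
Reactants: 8 2-[2,4-dimethoxy-6-(2,4,6-trimethoxyphenoxy)phenoxy]-4,6-dimethoxyphenol
Product: 9 2-[2,4-dimethoxy-6-(2,4,6-trimethoxyphenoxy)phenoxy]-4,6-dimethoxyphenyl trifluoromethanesulfonate
Conditions: Tf2O, pyridine, CH2Cl2, 0 °C
Reagents that add atoms: trifluoromethanesulfonic anhydride, O=S(=O)(OS(=O)(=O)C(F)(F)F)C(F)(F)F
Why: O-sulfonylation of the phenol to an aryl triflate as the electrophile for cross-coupling.

Step 6
Reactants: 10 3,5-dimethoxyphenol
Product: 11 1,3-dimethoxy-5-(methoxymethoxy)benzene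
Conditions: NaH, MOMCl, THF, 0 °C to rt
Reagents that add atoms: chloromethyl methyl ether, COCCl
Why: Williamson-type O-alkylation giving a MOM ether that protects the phenol and directs ortho-lithiation.

Step 7
Reactants: 11 1,3-dimethoxy-5-(methoxymethoxy)benzene; 9 aryl triflate of rings F–H
Product: 14 2'-[2,4-dimethoxy-6-(2,4,6-trimethoxyphenoxy)phenoxy]-4,4',6,6'-tetramethoxy-2-(methoxymethoxy)-1,1'-biphenyl, via aryllithium 12 (not isolated), via arylzinc chloride 13 (not isolated)
Conditions: n-BuLi, THF, 0 °C; ZnCl2; then 9, Pd2(dba)3, RuPhos, THF/NMP, 70 °C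
Reagents that add atoms: none
Why: directed ortho-lithiation between OMOM and OMe, transmetalation to zinc and Negishi coupling with the triflate, using a RuPhos-ligated zerovalent palladium catalyst suited to tetra-ortho-substituted biaryls.

Step 8
Reactants: 14 MOM-protected biaryl of rings E–H
Product: 15 2'-[2,4-dimethoxy-6-(2,4,6-trimethoxyphenoxy)phenoxy]-4,4',6,6'-tetramethoxy-[1,1'-biphenyl]-2-ol
Conditions: 3 M HCl (aq), MeOH/THF, 50 °C
Reagents that add atoms: none
Why: acid-catalysed acetal cleavage of the MOM ether, to which the methyl and diaryl ethers are inert.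

Step 9
Reactants: 16 2-bromo-1,3-dimethoxybenzene
Product: 18 4-bromo-3,5-dimethoxyphenol, via pinacol boronate 17 (not isolated)
Conditions: [Ir(OMe)(cod)]2, dtbpy, B2pin2, THF, 80 °C; then H2O2, NaOH (aq), 0 °C
Reagents that add atoms: hydrogen peroxide, OO
Why: sterically controlled iridium-catalysed C–H borylation at C5, the only C–H without an ortho substituent, then oxidation of the C–B bond to the phenol.

Step 10
Reactants: 18 4-bromo-3,5-dimethoxyphenol
Product: 19 4-bromo-2-iodo-3,5-dimethoxyphenol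
Conditions: NIS (1.0 equiv), MeCN, 0 °C
Reagents that add atoms: N-iodosuccinimide, O=C1CCC(=O)N1I
Why: electrophilic aromatic iodination ortho to the hydroxyl, the two ortho positions being equivalent and the para position blocked by bromine.

Step 11
Reactants: 19 4-bromo-2-iodo-3,5-dimethoxyphenol
Product: 20 4-bromo-2-iodo-5-methoxybenzene-1,3-diol
Conditions: BBr3 (2.2 equiv), CH2Cl2, −78 to −10 °C; then H2O
Reagents that add atoms: none
Why: Lewis-acid ether cleavage in which the methoxy group flanked by iodine and bromine, twisted out of the ring plane and therefore the most Lewis basic, should be cleaved first.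

Step 12
Reactants: 20 4-bromo-2-iodo-5-methoxybenzene-1,3-diol; 2 2-fluoro-4,6-dimethoxybenzaldehyde
Product: 21 2-(4-bromo-3-hydroxy-2-iodo-5-methoxyphenoxy)-4,6-dimethoxybenzaldehyde
Conditions: K2CO3 (2.5 equiv), DMSO, 90 °C
Reagents that add atoms: none
Why: SNAr in which, within the dianion, the oxide with only one ortho halogen is more basic and far less hindered than the oxide between iodine and bromine, which also stays free as the more stabilised phenoxide.

Step 13
Reactants: 21 2-(4-bromo-3-hydroxy-2-iodo-5-methoxyphenoxy)-4,6-dimethoxybenzaldehyde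
Product: 22 2-[4-bromo-2-iodo-5-methoxy-3-(methoxymethoxy)phenoxy]-4,6-dimethoxybenzaldehyde
Conditions: MOMCl, K2CO3, DMF, rt
Reagents that add atoms: chloromethyl methyl ether, COCCl
Why: Williamson-type O-alkylation of the acidic phenol to a MOM ether that masks O1 of the future dibenzofuran.

Step 14
Reactants: 22 2-[4-bromo-2-iodo-5-methoxy-3-(methoxymethoxy)phenoxy]-4,6-dimethoxybenzaldehyde
Product: 23 2-bromo-3,7,9-trimethoxy-1-(methoxymethoxy)dibenzo[b,d]furan-6-carbaldehyde
Conditions: Pd(OAc)2, PPh3, K2CO3, PivOH (cat.), DMA, 100 °C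
Reagents that add atoms: none
Why: intramolecular palladium-catalysed direct arylation (concerted metalation–deprotonation) in which zerovalent palladium inserts into C–I in preference to the bromide flanked by two alkoxy groups, and the aryl–palladium attacks the only free position ortho to the ether oxygen on the aldehyde ring, closing the furan.

Step 15
Reactants: 23 2-bromo-3,7,9-trimethoxy-1-(methoxymethoxy)dibenzo[b,d]furan-6-carbaldehyde
Product: 25 2-bromo-3,7,9-trimethoxy-1-(methoxymethoxy)dibenzo[b,d]furan-6-ol, via aryl formate 24 (not isolated)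
Conditions: mCPBA, CH2Cl2, 0 °C to rt; then K2CO3, MeOH, rt
Reagents that add atoms: mCPBA, O=C(OO)c1cccc(Cl)c1
Why: Dakin-type Baeyer–Villiger oxidation of the aldehyde flanked by OMe and the furan oxygen and para to OMe, then formate methanolysis.

Step 16
Reactants: 25 2-bromo-3,7,9-trimethoxy-1-(methoxymethoxy)dibenzo[b,d]furan-6-ol; 26 (3,5-dimethoxyphenyl)boronic acid
Product: 27 2-bromo-6-(3,5-dimethoxyphenoxy)-3,7,9-trimethoxy-1-(methoxymethoxy)dibenzo[b,d]furan
Conditions: Cu(OAc)2 (2 equiv), pyridine, 4 Å MS, CH2Cl2, air, rt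
Reagents that add atoms: none
Why: Chan–Lam O-arylation, an oxidative copper-mediated coupling at room temperature that tolerates di-ortho-substituted phenols and leaves the aryl bromide untouched.

Step 17
Reactants: 27 2-bromo-6-(3,5-dimethoxyphenoxy)-3,7,9-trimethoxy-1-(methoxymethoxy)dibenzo[b,d]furan
Product: 28 2-bromo-6-(3,5-dimethoxyphenoxy)-3,7,9-trimethoxydibenzo[b,d]furan-1-ol
Conditions: 3 M HCl (aq), MeOH/THF, 50 °C
Reagents that add atoms: none
Why: acid-catalysed acetal cleavage of the MOM ether, freeing only O1.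

Step 18
Reactants: 28 2-bromo-6-(3,5-dimethoxyphenoxy)-3,7,9-trimethoxydibenzo[b,d]furan-1-ol; 29 2,6-difluoro-3,5-dimethoxybenzaldehyde
Product: 30 2-{[2-bromo-6-(3,5-dimethoxyphenoxy)-3,7,9-trimethoxydibenzo[b,d]furan-1-yl]oxy}-6-fluoro-3,5-dimethoxybenzaldehyde
Conditions: 29 (3 equiv), Cs2CO3, DMSO, 110 °C
Reagents that add atoms: none
Why: SNAr on one of the two equivalent fluorides ortho to the formyl group, so no regiochemical question arises and excess difluoride suppresses double substitution.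

Step 19
Reactants: 30 mono(aryloxy)fluorobenzaldehyde of rings A–D; 15 biaryl arm phenol of rings E–H
Product: 31 3,5-dimethoxybenzaldehyde bearing the dibenzofuran-1-yloxy group of 28 at C2 plus the biphenyl-2-yloxy group of 15 at C6
Conditions: Cs2CO3, DMSO, 130 °C
Reagents that add atoms: none
Why: SNAr on the remaining fluoride ortho to the formyl group, fluoride being a far better leaving group than the aryloxide already in place.

Step 20
Reactants: 31 bis(aryloxy)benzaldehyde
Product: 33 3,5-dimethoxyphenol bearing the dibenzofuran-1-yloxy group at C2 plus the biphenyl-2-yloxy group at C6, via aryl formate 32 (not isolated)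
Conditions: mCPBA, CH2Cl2, 0 °C to rt; then K2CO3, MeOH, rt
Reagents that add atoms: mCPBA, O=C(OO)c1cccc(Cl)c1
Why: Dakin-type Baeyer–Villiger oxidation of the 2,6-bis(aryloxy)benzaldehyde, which places the nucleophilic oxygen on the carbon between the two aryl ethers.

Step 21
Reactants: 33 open 2-(2-bromoaryloxy)phenol of rings A–H
Product: 34 hexadecamethyl ether of the target
Conditions: CuI (0.3 equiv), picolinic acid (0.6 equiv), K3PO4, DMSO (5 mM), 100 °C, Ar
Reagents that add atoms: none
Why: Intramolecular Ullmann ether synthesis: the phenoxide of ring D binds picolinate-ligated monovalent copper, the C2–Br bond of ring C adds oxidatively to give a trivalent arylcopper aryloxide, and C–O reductive elimination forms the O–C2 bond and returns monovalent copper. The closest known reaction type is the copper-catalysed cyclisation of 2-(2-halophenoxy)phenols to dibenzo-1,4-dioxins. The dioxin closes in a six-membered mode, the oxygen attacking the sp2 carbon ortho to the existing O1 ether bridge; no other ring size is open because C2–Br is the only halide and the phenol the only free hydroxyl. No stereocentre is formed. The step needs a defined dioxin orientation and cyclisation in preference to intermolecular coupling or hydrodebromination: the orientation was fixed in steps 18 and 20 (O1 on the former C–F carbon, the free oxygen on the former formyl carbon) and cannot scramble by Smiles rearrangement because neither ring is SNAr-active after the Dakin oxidation, and high dilution favours ring closure.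

Step 22
Reactants: 34 hexadecamethyl ether of the target
Product: 35 target CNP0192765.0
Conditions: BBr3 (excess), CH2Cl2, −78 °C to rt; then MeOH, H2O
Reagents that add atoms: none
Why: Lewis-acid cleavage of all sixteen aryl methyl ethers, to which the diaryl ether, dibenzofuran and dioxin C–O bonds are inert.

Compound list
1 | 2,4,6-trimethoxyphenol | COc1cc(OC)c(O)c(OC)c1 | starting material
2 | 2-fluoro-4,6-dimethoxybenzaldehyde | COc1cc(F)c(C=O)c(OC)c1 | starting material
3 | 2,4-dimethoxy-6-(2,4,6-trimethoxyphenoxy)benzaldehyde | COc1cc(OC)c(C=O)c(Oc2c(OC)cc(OC)cc2OC)c1 | intermediate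
4 | 2,4-dimethoxy-6-(2,4,6-trimethoxyphenoxy)phenyl formate | COc1cc(OC)c(OC=O)c(Oc2c(OC)cc(OC)cc2OC)c1 | intermediate
5 | 2,4-dimethoxy-6-(2,4,6-trimethoxyphenoxy)phenol | COc1cc(OC)c(O)c(Oc2c(OC)cc(OC)cc2OC)c1 | intermediate
6 | 2-[2,4-dimethoxy-6-(2,4,6-trimethoxyphenoxy)phenoxy]-4,6-dimethoxybenzaldehyde | COc1cc(OC)c(C=O)c(Oc2c(OC)cc(OC)cc2Oc2c(OC)cc(OC)cc2OC)c1 | intermediate
7 | 2-[2,4-dimethoxy-6-(2,4,6-trimethoxyphenoxy)phenoxy]-4,6-dimethoxyphenyl formate | COc1cc(OC)c(OC=O)c(Oc2c(OC)cc(OC)cc2Oc2c(OC)cc(OC)cc2OC)c1 | intermediate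
8 | 2-[2,4-dimethoxy-6-(2,4,6-trimethoxyphenoxy)phenoxy]-4,6-dimethoxyphenol | COc1cc(OC)c(O)c(Oc2c(OC)cc(OC)cc2Oc2c(OC)cc(OC)cc2OC)c1 | intermediate
9 | 2-[2,4-dimethoxy-6-(2,4,6-trimethoxyphenoxy)phenoxy]-4,6-dimethoxyphenyl trifluoromethanesulfonate | COc1cc(OC)c(OS(=O)(=O)C(F)(F)F)c(Oc2c(OC)cc(OC)cc2Oc2c(OC)cc(OC)cc2OC)c1 | intermediate
10 | 3,5-dimethoxyphenol | COc1cc(O)cc(OC)c1 | starting material
11 | 1,3-dimethoxy-5-(methoxymethoxy)benzene | COCOc1cc(OC)cc(OC)c1 | intermediate
12 | [2,4-dimethoxy-6-(methoxymethoxy)phenyl]lithium | [Li]c1c(OCOC)cc(OC)cc1OC | intermediate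
13 | [2,4-dimethoxy-6-(methoxymethoxy)phenyl]zinc chloride | Cl[Zn]c1c(OCOC)cc(OC)cc1OC | intermediate
14 | 2'-[2,4-dimethoxy-6-(2,4,6-trimethoxyphenoxy)phenoxy]-4,4',6,6'-tetramethoxy-2-(methoxymethoxy)-1,1'-biphenyl | COCOc1cc(OC)cc(OC)c1-c1c(OC)cc(OC)cc1Oc1c(OC)cc(OC)cc1Oc1c(OC)cc(OC)cc1OC | intermediate
15 | 2'-[2,4-dimethoxy-6-(2,4,6-trimethoxyphenoxy)phenoxy]-4,4',6,6'-tetramethoxy-[1,1'-biphenyl]-2-ol | Oc1cc(OC)cc(OC)c1-c1c(OC)cc(OC)cc1Oc1c(OC)cc(OC)cc1Oc1c(OC)cc(OC)cc1OC | intermediate
16 | 2-bromo-1,3-dimethoxybenzene | COc1cccc(OC)c1Br | starting material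
17 | 2-(4-bromo-3,5-dimethoxyphenyl)-4,4,5,5-tetramethyl-1,3,2-dioxaborolane | COc1cc(B2OC(C)(C)C(C)(C)O2)cc(OC)c1Br | intermediate
18 | 4-bromo-3,5-dimethoxyphenol | COc1cc(O)cc(OC)c1Br | intermediate
19 | 4-bromo-2-iodo-3,5-dimethoxyphenol | COc1cc(O)c(I)c(OC)c1Br | intermediate
20 | 4-bromo-2-iodo-5-methoxybenzene-1,3-diol | COc1cc(O)c(I)c(O)c1Br | intermediate
21 | 2-(4-bromo-3-hydroxy-2-iodo-5-methoxyphenoxy)-4,6-dimethoxybenzaldehyde | COc1cc(OC)c(C=O)c(Oc2cc(OC)c(Br)c(O)c2I)c1 | intermediate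
22 | 2-[4-bromo-2-iodo-5-methoxy-3-(methoxymethoxy)phenoxy]-4,6-dimethoxybenzaldehyde | COCOc1c(Br)c(OC)cc(Oc2cc(OC)cc(OC)c2C=O)c1I | intermediate
23 | 2-bromo-3,7,9-trimethoxy-1-(methoxymethoxy)dibenzo[b,d]furan-6-carbaldehyde | O=Cc1c(OC)cc(OC)c2c1oc1cc(OC)c(Br)c(OCOC)c12 | intermediate
24 | 2-bromo-3,7,9-trimethoxy-1-(methoxymethoxy)dibenzo[b,d]furan-6-yl formate | O=COc1c(OC)cc(OC)c2c1oc1cc(OC)c(Br)c(OCOC)c12 | intermediate
25 | 2-bromo-3,7,9-trimethoxy-1-(methoxymethoxy)dibenzo[b,d]furan-6-ol | Oc1c(OC)cc(OC)c2c1oc1cc(OC)c(Br)c(OCOC)c12 | intermediate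
26 | (3,5-dimethoxyphenyl)boronic acid | COc1cc(OC)cc(B(O)O)c1 | starting material
27 | 2-bromo-6-(3,5-dimethoxyphenoxy)-3,7,9-trimethoxy-1-(methoxymethoxy)dibenzo[b,d]furan | COc1cc(OC)cc(Oc2c(OC)cc(OC)c3c2oc2cc(OC)c(Br)c(OCOC)c23)c1 | intermediate
28 | 2-bromo-6-(3,5-dimethoxyphenoxy)-3,7,9-trimethoxydibenzo[b,d]furan-1-ol | COc1cc(OC)cc(Oc2c(OC)cc(OC)c3c2oc2cc(OC)c(Br)c(O)c23)c1 | intermediate
29 | 2,6-difluoro-3,5-dimethoxybenzaldehyde | COc1cc(OC)c(F)c(C=O)c1F | starting material
30 | 2-{[2-bromo-6-(3,5-dimethoxyphenoxy)-3,7,9-trimethoxydibenzo[b,d]furan-1-yl]oxy}-6-fluoro-3,5-dimethoxybenzaldehyde | COc1cc(OC)cc(Oc2c(OC)cc(OC)c3c2oc2cc(OC)c(Br)c(Oc4c(OC)cc(OC)c(F)c4C=O)c23)c1 | intermediate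
31 | 3,5-dimethoxybenzaldehyde with the dibenzofuran-1-yloxy group of 28 at C2 and the biphenyl-2-yloxy group of 15 at C6 | COc1cc(OC)cc(Oc2c(OC)cc(OC)c3c2oc2cc(OC)c(Br)c(Oc4c(OC)cc(OC)c(Oc5cc(OC)cc(OC)c5-c5c(OC)cc(OC)cc5Oc5c(OC)cc(OC)cc5Oc5c(OC)cc(OC)cc5OC)c4C=O)c23)c1 | intermediate
32 | formate ester of phenol 33 | COc1cc(OC)cc(Oc2c(OC)cc(OC)c3c2oc2cc(OC)c(Br)c(Oc4c(OC)cc(OC)c(Oc5cc(OC)cc(OC)c5-c5c(OC)cc(OC)cc5Oc5c(OC)cc(OC)cc5Oc5c(OC)cc(OC)cc5OC)c4OC=O)c23)c1 | intermediate
33 | 3,5-dimethoxyphenol with the dibenzofuran-1-yloxy group of 28 at C2 and the biphenyl-2-yloxy group of 15 at C6 | COc1cc(OC)cc(Oc2c(OC)cc(OC)c3c2oc2cc(OC)c(Br)c(Oc4c(OC)cc(OC)c(Oc5cc(OC)cc(OC)c5-c5c(OC)cc(OC)cc5Oc5c(OC)cc(OC)cc5Oc5c(OC)cc(OC)cc5OC)c4O)c23)c1 | intermediate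
34 | hexadecamethyl ether of the target (all sixteen OH as OMe, full ring skeleton) | COc1cc(OC)cc(Oc2c(OC)cc(OC)c3c2oc2cc(OC)c4c(c23)Oc2c(OC)cc(OC)c(Oc3cc(OC)cc(OC)c3-c3c(OC)cc(OC)cc3Oc3c(OC)cc(OC)cc3Oc3c(OC)cc(OC)cc3OC)c2O4)c1 | intermediate
35 | CNP0192765.0 | Oc1cc(O)cc(Oc2c(O)cc(O)c3c2oc2cc(O)c4c(c23)Oc2c(O)cc(O)c(Oc3cc(O)cc(O)c3-c3c(O)cc(O)cc3Oc3c(O)cc(O)cc3Oc3c(O)cc(O)cc3O)c2O4)c1 | target

Total step count: 22 steps.
Longest linear sequence: 14 steps (steps 9 to 22, from 16 to 35).

Steps most likely to fail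

1. Step 18 (and its twin, step 19). Both substitutions bring a hindered phenoxide onto a fluoride activated by a single formyl group, which can twist out of conjugation once one ortho aryloxy group is in place. Slow substitution, with aldehyde decomposition at the temperature then needed, is the risk. The fallback moves the linchpin to the nitrile oxidation level. It sets out from 29: oxidative amination–dehydration (I2, aqueous NH3, THF) would give 2,6-difluoro-3,5-dimethoxybenzonitrile F1, whose linear cyano group stays conjugated and does not hinder the ortho positions. SNAr with 28 (Cs2CO3, DMSO) would give the mono(aryloxy)fluorobenzonitrile F2, and SNAr with 15 the bis(aryloxy)benzonitrile F3. Reduction of F3 with DIBAL-H (toluene, −78 °C, then aqueous acid) would give aldehyde 31, where the route is rejoined.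

2. Step 7. Transmetalation onto a di-ortho-substituted aryl–palladium triflate complex and reductive elimination of a tetra-ortho-oxygenated biaryl may be slower than protodemetalation of 13 or loss of the triflate. The fallback replaces cross-coupling by carbonyl addition. It sets out from phenol 8: oxidation with PhI(OAc)2 in MeOH would give the para-quinone monoketal F4. Addition of aryllithium 12 to its carbonyl group (THF, −78 °C) would give the racemic para-quinol ketal F5. Reductive aromatisation of F5 with Zn in AcOH would expel hydroxide and one methoxide and return biaryl 14.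

3. Step 14. Insertion of zerovalent palladium into the C2–Br bond of substrate or product (debromination, oligomers) and slow closure into the congested bay between O1 and the C9 methoxy group are the risks. The fallback is a metal-free photochemical cyclisation that sets out from 22 and returns at 23. Irradiation (300 nm, MeCN, K2CO3) would homolyse only the weak C–I bond, and the aryl radical would close onto the neighbouring ring by homolytic aromatic substitution. No new compound is involved.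

Further compounds
F1 | step 18 | 2,6-difluoro-3,5-dimethoxybenzonitrile | COc1cc(OC)c(F)c(C#N)c1F
F2 | step 18 | 2-{[2-bromo-6-(3,5-dimethoxyphenoxy)-3,7,9-trimethoxydibenzo[b,d]furan-1-yl]oxy}-6-fluoro-3,5-dimethoxybenzonitrile | COc1cc(OC)cc(Oc2c(OC)cc(OC)c3c2oc2cc(OC)c(Br)c(Oc4c(OC)cc(OC)c(F)c4C#N)c23)c1
F3 | step 18 | 3,5-dimethoxybenzonitrile with the dibenzofuran-1-yloxy group of 28 at C2 and the biphenyl-2-yloxy group of 15 at C6 | COc1cc(OC)cc(Oc2c(OC)cc(OC)c3c2oc2cc(OC)c(Br)c(Oc4c(OC)cc(OC)c(Oc5cc(OC)cc(OC)c5-c5c(OC)cc(OC)cc5Oc5c(OC)cc(OC)cc5Oc5c(OC)cc(OC)cc5OC)c4C#N)c23)c1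
F4 | step 7 | 2-[2,4-dimethoxy-6-(2,4,6-trimethoxyphenoxy)phenoxy]-4,4,6-trimethoxycyclohexa-2,5-dien-1-one | COC1=CC(OC)(OC)C=C(Oc2c(OC)cc(OC)cc2Oc2c(OC)cc(OC)cc2OC)C1=O
F5 | step 7 | racemic 1-[2,4-dimethoxy-6-(methoxymethoxy)phenyl]-2-[2,4-dimethoxy-6-(2,4,6-trimethoxyphenoxy)phenoxy]-4,4,6-trimethoxycyclohexa-2,5-dien-1-ol | COC1=CC(OC)(OC)C=C(Oc2c(OC)cc(OC)cc2Oc2c(OC)cc(OC)cc2OC)C1(O)c3c(OCOC)cc(OC)cc3OC
F0 | step 14 | none | none
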